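## Retrosynthetic overview
1. Feature: ring B is a benzene ring with oxygen on B1 (free OH), B3 (ether O to ring A) and B5 (ether O to ring C), and hydrogen on B2, B4 and B6. Each ether oxygen sits between two ortho oxygens of ring A or ring C, so both aryl–O bonds are best made before ring B exists.
2. Ring B is cut at B4–B5 and B1–B6. B1–B4 come from a 3-aryloxy silyl ketene acetal diene (aryl = ring A) and B5–B6 from a methyl 3-aryloxypropiolate (aryl = C–D biaryl). The ester on B6 is a traceless activator.
3. The diene goes back to 2,4,6-trimethoxyphenol and methyl but-2-ynoate (oxa-Michael addition, O-silylation). The ynoate goes back to the C–D phenol, trichloroethylene and methyl chloroformate.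
4. The C–D phenol comes from Ullmann homocoupling of 2-iodo-1,3,5-trimethoxybenzene, monoformylation and Baeyer–Villiger oxidation.
5. Ring order: A, C and D are bought as arenes, the C–D bond is made first, and ring B is the only ring built and is closed last. Ester removal and ninefold O-demethylation finish the route.

Key step: step 10

Remark on the chemistry: the target has no stereocentre. The C–D axis is not stereogenic because ring D carries identical groups at both ortho positions. The ketene acetal geometry and the transient ketal centre of the cycloadduct vanish on aromatization, so no stereocontrol is needed.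

## Route

Step 1
Reactants: 1 2,4,6-trimethoxybenzaldehyde
Product: 3 2,4,6-trimethoxyphenol, via aryl formate 2 (not isolated)
Conditions: mCPBA (1.2 equiv), CH2Cl2, 0 °C → rt; aq. NaHCO3 wash; then K2CO3 (cat.), MeOH, rt
Reagents that add atoms: mCPBA, O=C(OO)c1cccc(Cl)c1
Why: Baeyer–Villiger (Dakin-type) oxidation, in which the very electron-rich aryl group migrates in preference to hydrogen and the resulting formate is cleaved by mild methanolysis.

Step 2
Reactants: 3 2,4,6-trimethoxyphenol; 4 methyl but-2-ynoate
Product: 5 methyl (E)-3-(2,4,6-trimethoxyphenoxy)but-2-enoate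
Conditions: Cs2CO3 (20 mol %), DMF, 60 °C
Reagents that add atoms: none
Why: Base-catalysed oxa-Michael addition of the phenoxide to the sterically open sp β-carbon, reversible enough to settle on the more stable E enol ether; phosphine catalysts are avoided because they would divert the ynoate to γ-addition.

Step 3
Reactants: 5 methyl (E)-3-(2,4,6-trimethoxyphenoxy)but-2-enoate
Product: 7 (1Z)-1-methoxy-1-(trimethylsilyloxy)-3-(2,4,6-trimethoxyphenoxy)buta-1,3-diene, via lithium dienolate 6 (not isolated)
Conditions: LiN(i-Pr)2 (commercial solution, 1.1 equiv), THF, −78 °C; TMSCl (1.3 equiv), −78 °C → rt; pentane trituration and filtration under Ar, used crude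
Reagents that add atoms: chlorotrimethylsilane, C[Si](C)(C)Cl
Why: Carbonyl-directed γ-deprotonation of the methyl group cis to the ester and O-silylation of the extended enolate, the same operation that turns methyl 3-methoxycrotonate into the Brassard diene.

Step 4
Reactants: 8 1,3,5-trimethoxybenzene
Product: 9 2-iodo-1,3,5-trimethoxybenzene
Conditions: NIS (1.0 equiv), MeCN, rt, dark
Reagents that add atoms: N-iodosuccinimide, O=C1CCC(=O)N1I
Why: Electrophilic aromatic iodination of a triply activated arene, held at the monoiodide by stoichiometry and by the steric and inductive brake of the first iodine.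

Step 5
Reactants: 9 2-iodo-1,3,5-trimethoxybenzene (two molecules)
Product: 10 2,2',4,4',6,6'-hexamethoxybiphenyl
Conditions: activated Cu bronze (4 equiv), neat melt, 230 °C, Ar
Reagents that add atoms: none
Why: Classical Ullmann biaryl homocoupling, which tolerates ortho-methoxy groups and, being a dimerization, raises no cross-selectivity question for the tetra-ortho-substituted C–D bond.

Step 6
Reactants: 10 2,2',4,4',6,6'-hexamethoxybiphenyl
Product: 12 2,2',4,4',6,6'-hexamethoxybiphenyl-3-carbaldehyde, via iminium salt 11 (not isolated)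
Conditions: POCl3 (0.9 equiv), DMF/ClCH2CH2Cl, 0 °C → rt; then ice/H2O
Reagents that add atoms: N,N-dimethylformamide, CN(C)C=O (formyl carbon); water, O (formyl oxygen)
Why: Vilsmeier–Haack formylation at one of four equivalent CH positions, each ortho/para to three methoxy groups; the iminium group shuts down its own ring, and limiting POCl3 with recycling of 10 restrains attack on the second ring.

Step 7
Reactants: 12 2,2',4,4',6,6'-hexamethoxybiphenyl-3-carbaldehyde
Product: 14 2,2',4,4',6,6'-hexamethoxybiphenyl-3-ol, via biaryl formate 13 (not isolated)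
Conditions: mCPBA (1.1 equiv), CH2Cl2, 0 °C → rt; aq. NaHCO3 wash; then K2CO3 (cat.), MeOH, rt
Reagents that add atoms: mCPBA, O=C(OO)c1cccc(Cl)c1
Why: Baeyer–Villiger (Dakin-type) oxidation as in step 1, with aryl migration much faster at 0 °C than peracid hydroxylation of ring D.

Step 8
Reactants: 14 2,2',4,4',6,6'-hexamethoxybiphenyl-3-ol; 15 trichloroethylene
Product: 16 3-{[(E)-1,2-dichloroethenyl]oxy}-2,2',4,4',6,6'-hexamethoxybiphenyl
Conditions: 15 (1.5 equiv), K2CO3 (2 equiv), DMF, 70 °C, closed vessel under Ar
Reagents that add atoms: none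
Why: Base-induced dehydrochlorination of trichloroethylene followed by anti addition of the phenoxide to the linear chloroalkyne, which the hindered oxygen can reach easily and which fixes the E geometry.

Step 9
Reactants: 16 3-{[(E)-1,2-dichloroethenyl]oxy}-2,2',4,4',6,6'-hexamethoxybiphenyl
Product: 19 methyl 3-[(2,2',4,4',6,6'-hexamethoxybiphenyl-3-yl)oxy]prop-2-ynoate, via chloroalkyne 17 (not isolated), via lithium acetylide 18 (not isolated)
Conditions: n-BuLi (2.1 equiv), THF, −78 → −40 °C; cannulated into ClCO2Me (2 equiv), THF, −78 → 0 °C; pH 7 buffer; Et3N-deactivated silica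
Reagents that add atoms: methyl chloroformate, COC(=O)Cl
Why: Ynol ether synthesis from a 1,2-dichlorovinyl ether (elimination of HCl, chlorine–lithium exchange, C-acylation of the acetylide), all fast at −78 °C where ring lithiation between methoxy groups is slow; inverse addition keeps the acetylide away from the product ester.

Step 10
Reactants: 7 (1Z)-1-methoxy-1-(trimethylsilyloxy)-3-(2,4,6-trimethoxyphenoxy)buta-1,3-diene; 19 methyl 3-[(2,2',4,4',6,6'-hexamethoxybiphenyl-3-yl)oxy]prop-2-ynoate
Product: 22 methyl 2-hydroxy-6-[(2,2',4,4',6,6'-hexamethoxybiphenyl-3-yl)oxy]-4-(2,4,6-trimethoxyphenoxy)benzoate, via cycloadduct 20 (not isolated), via silyl ether 21 (not isolated)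
Conditions: 7 (2 equiv), toluene (1 M), 110 °C, sealed tube, Ar; then 1 M HCl, THF, rt
Reagents that add atoms: none
Why: Diene 7 and the polarised ynoate 19 should combine in a concerted but strongly asynchronous normal-electron-demand [4+2] cycloaddition in which the unsubstituted CH2 terminus (B4) bonds first to the aryloxy-bearing sp carbon (B5) and the ketene acetal carbon (B1) closes onto the ester-bearing carbon (B6), giving cyclohexa-1,4-diene 20, which loses methanol to silyl ether 21 and is desilylated by dilute acid to the hydrogen-bonded salicylate 22. The closest known reaction type is the Diels–Alder/aromatization of 1-alkoxy-1-silyloxy-3-oxybutadienes (Brassard-type dienes) with acetylenic esters, which gives resorcylates. Ring B, the only ring closed, forms by intermolecular [4+2] closure that makes B4–B5 and B1–B6 in one operation. The only new stereocentre is the mixed ketal carbon B1 of 20, which forms racemic and is erased on aromatization, so nothing has to control it. The selectivity needed is regiochemical and is secured twice: the largest HOMO coefficient of the vinylogous ketene acetal lies on B4, and in 19 both the ester and the ynol ether oxygen make B5 the electrophilic carbon, so only the 1,3,5-oxygen pattern can result. The donor oxygen lowers the dienophilicity of 19 relative to a plain propiolate, which is answered by heat, high concentration and surplus 7 (which reverts to 5 on the acidic work-up), while the aryl ynol ether lacks the β-hydrogen needed for retro-ene loss of a ketene and should withstand the temperature.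

Step 11
Reactants: 22 methyl 2-hydroxy-6-[(2,2',4,4',6,6'-hexamethoxybiphenyl-3-yl)oxy]-4-(2,4,6-trimethoxyphenoxy)benzoate
Product: 23 2-hydroxy-6-[(2,2',4,4',6,6'-hexamethoxybiphenyl-3-yl)oxy]-4-(2,4,6-trimethoxyphenoxy)benzoic acid
Conditions: KOH (10 equiv), DMSO/H2O 4:1, 90 °C; then 1 M HCl, 0 °C, pH 3
Reagents that add atoms: potassium hydroxide, [K+].[OH-] (carboxyl oxygen)
Why: Saponification of a di-ortho-substituted benzoate with poorly solvated hydroxide in DMSO; the B1 phenoxide that forms first leaves ring B too electron-rich for SNAr loss of either aryloxide.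

Step 12
Reactants: 23 2-hydroxy-6-[(2,2',4,4',6,6'-hexamethoxybiphenyl-3-yl)oxy]-4-(2,4,6-trimethoxyphenoxy)benzoic acid
Product: 24 3-[(2,2',4,4',6,6'-hexamethoxybiphenyl-3-yl)oxy]-5-(2,4,6-trimethoxyphenoxy)phenol
Conditions: Ag2CO3 (10 mol %), AcOH (5 mol %), DMSO, 120 °C
Reagents that add atoms: none
Why: Silver-catalysed protodecarboxylation of an ortho-substituted benzoic acid, made easy because the ipso carbon B6 is ortho/para to three oxygen donors; any loss of CO2 already in step 11 only leads on to 24.

Step 13
Reactants: 24 3-[(2,2',4,4',6,6'-hexamethoxybiphenyl-3-yl)oxy]-5-(2,4,6-trimethoxyphenoxy)phenol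
Product: 25 3-[3-hydroxy-5-(2,4,6-trihydroxyphenoxy)phenoxy]biphenyl-2,2',4,4',6,6'-hexol (CNP0260439.0)
Conditions: BBr3 (20 equiv), CH2Cl2, −78 °C → rt, Ar; then H2O, 0 °C; EtOAc extraction; C18 chromatography with degassed H2O/MeOH
Reagents that add atoms: none
Why: Lewis-acid ether cleavage in which bromide attacks the methyl carbon of each boron-complexed methoxy group by SN2; the two diaryl ether linkages and the biaryl bond offer no sp3 carbon and should stay intact.

## Compound list
1 | 2,4,6-trimethoxybenzaldehyde | COc1cc(OC)c(C=O)c(OC)c1 | starting material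
2 | 2,4,6-trimethoxyphenyl formate | COc1cc(OC)c(OC=O)c(OC)c1 | intermediate (not isolated)
3 | 2,4,6-trimethoxyphenol | COc1cc(OC)c(O)c(OC)c1 | intermediate
4 | methyl but-2-ynoate | CC#CC(=O)OC | starting material
5 | methyl (E)-3-(2,4,6-trimethoxyphenoxy)but-2-enoate | C/C(Oc1c(OC)cc(OC)cc1OC)=C\C(=O)OC | intermediate
6 | lithium 1-methoxy-3-(2,4,6-trimethoxyphenoxy)buta-1,3-dien-1-olate (O–Li cis to C3) | C=C(Oc1c(OC)cc(OC)cc1OC)/C=C(/OC)[O-].[Li+] | intermediate (not isolated)
7 | (1Z)-1-methoxy-1-(trimethylsilyloxy)-3-(2,4,6-trimethoxyphenoxy)buta-1,3-diene | C=C(Oc1c(OC)cc(OC)cc1OC)/C=C(/OC)O[Si](C)(C)C | intermediate (key-step precursor)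
8 | 1,3,5-trimethoxybenzene | COc1cc(OC)cc(OC)c1 | starting material
9 | 2-iodo-1,3,5-trimethoxybenzene | COc1cc(OC)c(I)c(OC)c1 | intermediate
10 | 2,2',4,4',6,6'-hexamethoxybiphenyl | COc1cc(OC)c(-c2c(OC)cc(OC)cc2OC)c(OC)c1 | intermediate
11 | [(2,2',4,4',6,6'-hexamethoxybiphenyl-3-yl)methylidene]dimethylammonium dichlorophosphate | C[N+](C)=Cc1c(OC)cc(OC)c(-c2c(OC)cc(OC)cc2OC)c1OC.[O-]P(=O)(Cl)Cl | intermediate (not isolated)
12 | 2,2',4,4',6,6'-hexamethoxybiphenyl-3-carbaldehyde | O=Cc1c(OC)cc(OC)c(-c2c(OC)cc(OC)cc2OC)c1OC | intermediate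
13 | 2,2',4,4',6,6'-hexamethoxybiphenyl-3-yl formate | O=COc1c(OC)cc(OC)c(-c2c(OC)cc(OC)cc2OC)c1OC | intermediate (not isolated)
14 | 2,2',4,4',6,6'-hexamethoxybiphenyl-3-ol | Oc1c(OC)cc(OC)c(-c2c(OC)cc(OC)cc2OC)c1OC | intermediate
15 | trichloroethylene | ClC=C(Cl)Cl | starting material
16 | 3-{[(E)-1,2-dichloroethenyl]oxy}-2,2',4,4',6,6'-hexamethoxybiphenyl | Cl/C=C(/Cl)Oc1c(OC)cc(OC)c(-c2c(OC)cc(OC)cc2OC)c1OC | intermediate
17 | 3-[(chloroethynyl)oxy]-2,2',4,4',6,6'-hexamethoxybiphenyl | ClC#COc1c(OC)cc(OC)c(-c2c(OC)cc(OC)cc2OC)c1OC | intermediate (not isolated)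
18 | lithium [(2,2',4,4',6,6'-hexamethoxybiphenyl-3-yl)oxy]acetylide | [Li]C#COc1c(OC)cc(OC)c(-c2c(OC)cc(OC)cc2OC)c1OC | intermediate (not isolated)
19 | methyl 3-[(2,2',4,4',6,6'-hexamethoxybiphenyl-3-yl)oxy]prop-2-ynoate | COC(=O)C#COc1c(OC)cc(OC)c(-c2c(OC)cc(OC)cc2OC)c1OC | intermediate (key-step precursor)
20 | methyl 2-[(2,2',4,4',6,6'-hexamethoxybiphenyl-3-yl)oxy]-6-methoxy-4-(2,4,6-trimethoxyphenoxy)-6-(trimethylsilyloxy)cyclohexa-1,4-diene-1-carboxylate (racemic) | COC(=O)C1=C(Oc2c(OC)cc(OC)c(-c3c(OC)cc(OC)cc3OC)c2OC)CC(Oc2c(OC)cc(OC)cc2OC)=CC1(OC)O[Si](C)(C)C | intermediate (not isolated)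
21 | methyl 2-[(2,2',4,4',6,6'-hexamethoxybiphenyl-3-yl)oxy]-4-(2,4,6-trimethoxyphenoxy)-6-(trimethylsilyloxy)benzoate | COC(=O)c1c(O[Si](C)(C)C)cc(Oc2c(OC)cc(OC)cc2OC)cc1Oc1c(OC)cc(OC)c(-c2c(OC)cc(OC)cc2OC)c1OC | intermediate (not isolated)
22 | methyl 2-hydroxy-6-[(2,2',4,4',6,6'-hexamethoxybiphenyl-3-yl)oxy]-4-(2,4,6-trimethoxyphenoxy)benzoate | COC(=O)c1c(O)cc(Oc2c(OC)cc(OC)cc2OC)cc1Oc1c(OC)cc(OC)c(-c2c(OC)cc(OC)cc2OC)c1OC | intermediate (key-step product)
23 | 2-hydroxy-6-[(2,2',4,4',6,6'-hexamethoxybiphenyl-3-yl)oxy]-4-(2,4,6-trimethoxyphenoxy)benzoic acid | OC(=O)c1c(O)cc(Oc2c(OC)cc(OC)cc2OC)cc1Oc1c(OC)cc(OC)c(-c2c(OC)cc(OC)cc2OC)c1OC | intermediate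
24 | 3-[(2,2',4,4',6,6'-hexamethoxybiphenyl-3-yl)oxy]-5-(2,4,6-trimethoxyphenoxy)phenol | Oc1cc(Oc2c(OC)cc(OC)cc2OC)cc(Oc2c(OC)cc(OC)c(-c3c(OC)cc(OC)cc3OC)c2OC)c1 | intermediate
25 | 3-[3-hydroxy-5-(2,4,6-trihydroxyphenoxy)phenoxy]biphenyl-2,2',4,4',6,6'-hexol | Oc1cc(Oc2c(O)cc(O)cc2O)cc(Oc2c(O)cc(O)c(-c3c(O)cc(O)cc3O)c2O)c1 | target

## Step count and risks
Total step count: 13. Longest linear sequence: 10 steps (steps 4–13, from 8 to 25).

**Risk 1, step 10.**
- What may go wrong: the cycloaddition may be too slow because the donor oxygen on B5 raises the LUMO of the ynoate. Thermal silyl migration and protodesilylation of the diene could then outrun ring closure. A stepwise addition could also expel aryloxide instead of closing the ring.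
- Fallback: ring B is bought instead of built. The fallback sets out from phenols 3 and 14 and comes back to the route at 25.
- Phenol 3 is coupled with an excess of 3,5-dibromoanisole in a copper-catalysed Ullmann diaryl ether synthesis (CuI, picolinic acid, K3PO4, DMSO, 90 °C). This should give 1-bromo-3-methoxy-5-(2,4,6-trimethoxyphenoxy)benzene F1.
- A second coupling of the same kind with phenol 14 should give 2,2',4,4',6,6'-hexamethoxy-3-[3-methoxy-5-(2,4,6-trimethoxyphenoxy)phenoxy]biphenyl F2.
- The BBr3 conditions of step 13 should then cleave all ten methyl ethers of F2 to give 25.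

**Risk 2, step 9.**
- What may go wrong: n-BuLi may lithiate the ring between two methoxy groups, the acetylide may attack the product ester, and the push–pull alkyne may be hydrated on work-up.
- Fallback: a route without organolithium reagents, which replaces steps 8 and 9. It sets out from 14 and comes back at 19.
- Phenol 14 is treated with methyl 3,3-dichloroacrylate (K2CO3, DMF, rt) in a vinylic addition–elimination. This should give methyl 3-chloro-3-[(2,2',4,4',6,6'-hexamethoxybiphenyl-3-yl)oxy]prop-2-enoate F3 as a mixture of double-bond isomers.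
- Both isomers should lose HCl with the non-nucleophilic base KN(SiMe3)2 (THF, −78 °C) by an E1cB path through the α-metalated acrylate, giving 19.

**Risk 3, step 13.**
- What may go wrong: partly cleaved boron aryloxides may precipitate and leave the ether cleavage incomplete. The free decaphenol may also be oxidised by air during chromatography.
- Fallback: derivatise, purify, then release. It sets out from 24 and comes back at 25.
- The crude product of the BBr3 treatment is not purified but peracetylated (Ac2O, pyridine, rt). This should give 3-[3-acetoxy-5-(2,4,6-triacetoxyphenoxy)phenoxy]biphenyl-2,2',4,4',6,6'-hexayl hexaacetate F4.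
- F4 is an air-stable decaacetate that can be separated on ordinary silica from congeners that still carry methyl groups.
- Acid-catalysed methanolysis (HCl in degassed MeOH, rt) followed by evaporation should then release 25 without chromatography of the free polyphenol.

## Further compounds
F1 | step 10 | 1-bromo-3-methoxy-5-(2,4,6-trimethoxyphenoxy)benzene | COc1cc(Br)cc(Oc2c(OC)cc(OC)cc2OC)c1
F2 | step 10 | 2,2',4,4',6,6'-hexamethoxy-3-[3-methoxy-5-(2,4,6-trimethoxyphenoxy)phenoxy]biphenyl | COc1cc(Oc2c(OC)cc(OC)cc2OC)cc(Oc2c(OC)cc(OC)c(-c3c(OC)cc(OC)cc3OC)c2OC)c1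
F3 | step 9 | methyl 3-chloro-3-[(2,2',4,4',6,6'-hexamethoxybiphenyl-3-yl)oxy]prop-2-enoate (mixture of double-bond isomers) | COC(=O)C=C(Cl)Oc1c(OC)cc(OC)c(-c2c(OC)cc(OC)cc2OC)c1OC
F4 | step 13 | 3-[3-acetoxy-5-(2,4,6-triacetoxyphenoxy)phenoxy]biphenyl-2,2',4,4',6,6'-hexayl hexaacetate | CC(=O)Oc1cc(Oc2c(OC(C)=O)cc(OC(C)=O)cc2OC(C)=O)cc(Oc2c(OC(C)=O)cc(OC(C)=O)c(-c3c(OC(C)=O)cc(OC(C)=O)cc3OC(C)=O)c2OC(C)=O)c1
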